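**Retrosynthetic overview**
- Enabling feature: the target is a 1,3-diol monoacetate with a free OH on C7 and the acetate on O9. Its six atoms C7–C8–C9–O9–C(acetyl)=O(acetyl) are the ring atoms of a 1,3-dioxan-4-one in which C7 and the acetyl carbon have exchanged oxidation levels. The target equals that dioxanone plus Ar–H.
- Key disconnection: the bond between C7 and the trimethoxyphenyl ring. A 3,4,5-trimethoxyphenyl Grignard reagent adds to (5R)-5-aryloxy-2-methyl-1,3-dioxan-4-one. Aryl addition, ring opening and an internal Tishchenko hydride shift then give the C–C bond, the C7 stereocentre and the O9 acetate in one operation.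
- The dioxanone comes from (R)-2-aryloxy-3-hydroxypropanoic acid and an acetaldehyde acetal. The C8–OAr bond comes from Mitsunobu inversion of an (S)-glycerate with 4-allyl-2,6-dimethoxyphenol.
- Rings: both arenes are bought. The only ring made is the temporary dioxanone (step 5), which is opened again in step 6.

Key step: step 6

Remark: C7, C8 and C9 denote the carbinol carbon, the aryloxy-bearing carbon and the acetoxymethyl carbon, and O7 and O9 their oxygens; the given SMILES corresponds to 7R,8R (threo), and the Grignard reagent is taken as the commercial THF solution.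

Step 1
Reactants: 1 methyl (4S)-2,2-dimethyl-1,3-dioxolane-4-carboxylate
Product: 2 methyl (2S)-2,3-dihydroxypropanoate
Conditions: AcOH/H2O (4:1), 40 °C
Reagents that add atoms: none
Why: Acid-catalysed acetal hydrolysis removes the isopropylidene group while the methyl ester survives and the stereocentre, which takes no part, is kept.

Step 2
Reactants: 2 methyl (2S)-2,3-dihydroxypropanoate
Product: 3 methyl (2S)-3-[(tert-butyldimethylsilyl)oxy]-2-hydroxypropanoate
Conditions: TBSCl (1.05 equiv), imidazole, CH2Cl2, 0 °C
Reagents that add atoms: tert-butyldimethylsilyl chloride, CC(C)(C)[Si](C)(C)Cl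
Why: Sterically governed selective silylation, in which the primary hydroxyl reacts much faster than the secondary, ester-deactivated hydroxyl that is needed free for step 3.

Step 3
Reactants: 3 methyl (2S)-3-[(tert-butyldimethylsilyl)oxy]-2-hydroxypropanoate; 4 4-allyl-2,6-dimethoxyphenol
Product: 5 methyl (2R)-2-(4-allyl-2,6-dimethoxyphenoxy)-3-[(tert-butyldimethylsilyl)oxy]propanoate
Conditions: PPh3, DIAD, THF, 0 °C → rt
Reagents that add atoms: none
Why: Mitsunobu etherification, in which the phenol displaces the oxyphosphonium group of the α-hydroxy ester by SN2 with inversion, so the (S)-carbinol becomes the (R)-aryl ether that is C8 of the target.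

Step 4
Reactants: 5 methyl (2R)-2-(4-allyl-2,6-dimethoxyphenoxy)-3-[(tert-butyldimethylsilyl)oxy]propanoate
Product: 7 (2R)-2-(4-allyl-2,6-dimethoxyphenoxy)-3-hydroxypropanoic acid, via lithium carboxylate 6 (not isolated)
Conditions: LiOH, THF/H2O, 0 °C; then 1 M HCl to pH 1, rt
Reagents that add atoms: lithium hydroxide, [Li+].[OH-]
Why: Ester saponification followed by acid-catalysed silyl ether hydrolysis in the same flask; at 0 °C hydroxide attacks the unhindered methyl ester faster than it removes C8–H, and the carboxylate 6 is no longer α-acidic, so the (R) centre should be kept.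

Step 5
Reactants: 7 (2R)-2-(4-allyl-2,6-dimethoxyphenoxy)-3-hydroxypropanoic acid
Product: 8 (5R)-5-(4-allyl-2,6-dimethoxyphenoxy)-2-methyl-1,3-dioxan-4-one (both C2 epimers, used together)
Conditions: MeCH(OMe)2, CSA (cat.), 4 Å MS, CH2Cl2, rt
Reagents that add atoms: acetaldehyde dimethyl acetal, CC(OC)OC
Why: Acid-catalysed transacetalisation of a β-hydroxy acid to a 1,3-dioxan-4-one, with the sieves taking up the methanol; C5 is not touched, and the new C2 centre needs no control because step 6 erases it.

Step 6
Reactants: 8 (5R)-5-(4-allyl-2,6-dimethoxyphenoxy)-2-methyl-1,3-dioxan-4-one; 9 (3,4,5-trimethoxyphenyl)magnesium bromide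
Product: 13 [(2R,3R)-2-(4-allyl-2,6-dimethoxyphenoxy)-3-hydroxy-3-(3,4,5-trimethoxyphenyl)propyl] acetate (target; 7R,8R), via cyclic hemiketal alkoxide 10 (not isolated), via keto hemiacetal alkoxide 11 (not isolated), via carbinol alkoxide 12 (not isolated)
Conditions: 9 (1.0 equiv, slow addition to 8), LaCl3·2LiCl (0.3 equiv), THF, −78 → −40 °C; then 0 °C; sat. aq NH4Cl, 0 °C
Reagents that add atoms: none
Why: Proposed new method: slow addition of 9 to 8 gives one carbonyl addition at C4 of the lactone (the future C7), as in the known single addition of aryl organometallics to six-membered lactones, and the hemiketal alkoxide 10 persists in the cold until 9 is consumed. On warming, 10 opens by expulsion of the acylal oxygen to ketone 11, in which O9 carries the metal alkoxide of an acetaldehyde hemiacetal, the very intermediate of the Evans–Tishchenko and aldol–Tishchenko reactions (the closest known reaction types, there assembled from a β-hydroxy ketone, an added aldehyde and a Sm, La or Li alkoxide), and an irreversible 1,5-hydride shift from the hemiacetal carbon to C7 turns that carbon into the O9 acetate and C7 into the carbinol 12. No ring is closed; the temporary dioxanone is opened and only the hydride-transfer transition state is cyclic (six-membered chair, Mg/La bridging O7 and the hemiacetal oxygen, both axial). The one new stereocentre, C7, is controlled by C8: with the trimethoxyphenyl group equatorial and the C8–OAr bond equatorial, i.e. antiperiplanar to the incoming hydride (polar Felkin–Anh) and gauche to O7 so that the ether oxygen and an ortho-methoxy oxygen can bind the same metal, the hydride, tethered through C9, reaches the face that gives 7R from 8R (threo). Both C2 epimers of 8 converge, since the hemiacetal alkoxide exchanges acetaldehyde reversibly before the slower hydride transfer and C2 ends as the trigonal acetyl carbon. The step needs mono-addition (stable 10, inverse addition), integrity of C8 (weakly basic La-modified reagent, rapid internal reduction of the ketone) and acetate on O9 only (the ester is formed on O9 and a cold, buffered quench forestalls 1,3-acyl migration), and the allyl group and the aryl ethers are inert to all species present.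

**Compound list**
1 | methyl (4S)-2,2-dimethyl-1,3-dioxolane-4-carboxylate | COC(=O)[C@@H]1COC(C)(C)O1 | starting material
2 | methyl (2S)-2,3-dihydroxypropanoate | COC(=O)[C@@H](O)CO | intermediate
3 | methyl (2S)-3-[(tert-butyldimethylsilyl)oxy]-2-hydroxypropanoate | COC(=O)[C@@H](O)CO[Si](C)(C)C(C)(C)C | intermediate
4 | 4-allyl-2,6-dimethoxyphenol | C=CCc1cc(OC)c(O)c(OC)c1 | starting material
5 | methyl (2R)-2-(4-allyl-2,6-dimethoxyphenoxy)-3-[(tert-butyldimethylsilyl)oxy]propanoate | C=CCc1cc(OC)c(O[C@H](CO[Si](C)(C)C(C)(C)C)C(=O)OC)c(OC)c1 | intermediate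
6 | lithium (2R)-2-(4-allyl-2,6-dimethoxyphenoxy)-3-[(tert-butyldimethylsilyl)oxy]propanoate | C=CCc1cc(OC)c(O[C@H](CO[Si](C)(C)C(C)(C)C)C(=O)[O-])c(OC)c1.[Li+] | intermediate
7 | (2R)-2-(4-allyl-2,6-dimethoxyphenoxy)-3-hydroxypropanoic acid | C=CCc1cc(OC)c(O[C@H](CO)C(=O)O)c(OC)c1 | intermediate
8 | (5R)-5-(4-allyl-2,6-dimethoxyphenoxy)-2-methyl-1,3-dioxan-4-one, C2 epimers | C=CCc1cc(OC)c(O[C@@H]2COC(C)OC2=O)c(OC)c1 | intermediate
9 | (3,4,5-trimethoxyphenyl)magnesium bromide | COc1cc([Mg]Br)cc(OC)c1OC | starting material
10 | bromomagnesium (5R)-5-(4-allyl-2,6-dimethoxyphenoxy)-2-methyl-4-(3,4,5-trimethoxyphenyl)-1,3-dioxan-4-olate, C2 and C4 undefined | C=CCc1cc(OC)c(O[C@@H]2COC(C)OC2(O[Mg]Br)c3cc(OC)c(OC)c(OC)c3)c(OC)c1 | intermediate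
11 | bromomagnesium 1-[(2R)-2-(4-allyl-2,6-dimethoxyphenoxy)-3-oxo-3-(3,4,5-trimethoxyphenyl)propoxy]ethanolate, hemiacetal carbon undefined | C=CCc1cc(OC)c(O[C@H](COC(C)O[Mg]Br)C(=O)c2cc(OC)c(OC)c(OC)c2)c(OC)c1 | intermediate
12 | bromomagnesium (1R,2R)-3-acetoxy-2-(4-allyl-2,6-dimethoxyphenoxy)-1-(3,4,5-trimethoxyphenyl)propan-1-olate | C=CCc1cc(OC)c(O[C@H](COC(C)=O)[C@H](O[Mg]Br)c2cc(OC)c(OC)c(OC)c2)c(OC)c1 | intermediate
13 | [(2R,3R)-2-(4-allyl-2,6-dimethoxyphenoxy)-3-hydroxy-3-(3,4,5-trimethoxyphenyl)propyl] acetate | C=CCc1cc(OC)c(O[C@H](COC(C)=O)[C@H](O)c2cc(OC)c(OC)c(OC)c2)c(OC)c1 | target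

Total step count: 6. Longest linear sequence: 6 steps (1 → 13); 4 and 9 enter as purchased fragments.

**Steps most likely to fail**

Step 6 (labelled step).
- What may go wrong: the hemiacetal alkoxide may shed acetaldehyde for good before it transfers hydride, so that the sequence stalls at the hydroxy-ketone stage. The released ketone may take up a second aryl group. C8 may enolise. The facial bias of the hydride shift may be too small.
- Fallback (known chemistry, from 5 back to 13): ester 5 is converted with MeNH(OMe)·HCl and i-PrMgCl into the Weinreb amide F1. This accepts 9 only once (Weinreb ketone synthesis, same aryl–C7 bond) to give the silyloxy ketone F2. HF·pyridine frees the β-hydroxy ketone F3. A standard Evans–Tishchenko reduction (SmI2 cat., excess acetaldehyde, THF, −10 °C) then sets the 7-OH and places the acetate on O9, reaching 13.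

Step 5.
- What may go wrong: under reversible acid conditions, intermolecular esterification (oligomers) or methyl ester formation may outrun closure of the acylal ring, and the product may hydrolyse during isolation.
- Fallback (from 7 back to 8): both acidic hydrogens are silylated (TMSCl, Et3N) to give the bis(trimethylsilyl) derivative F4. The ring is then closed irreversibly by TMSOTf-catalysed silyl-transfer acetalisation with acetaldehyde in CH2Cl2 at −78 °C, driven by Si–O bond formation.

Step 3.
- What may go wrong: slow attack of the di-ortho-substituted phenol on the oxyphosphonium ion may let β-elimination to the acrylate and alkylation of the hydrazide compete, with erosion of configurational purity.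
- Fallback (from 3 and 4 back to 5): alcohol 3 is activated as the triflate F5 (Tf2O, 2,6-lutidine, CH2Cl2, −78 °C). It is then displaced by the potassium phenoxide of 4 (K2CO3, MeCN, 0 °C) in a plain SN2 reaction with the same inversion.

**Further compounds**
F1 | step 6 | (2R)-2-(4-allyl-2,6-dimethoxyphenoxy)-3-[(tert-butyldimethylsilyl)oxy]-N-methoxy-N-methylpropanamide | C=CCc1cc(OC)c(O[C@H](CO[Si](C)(C)C(C)(C)C)C(=O)N(C)OC)c(OC)c1
F2 | step 6 | (2R)-2-(4-allyl-2,6-dimethoxyphenoxy)-3-[(tert-butyldimethylsilyl)oxy]-1-(3,4,5-trimethoxyphenyl)propan-1-one | C=CCc1cc(OC)c(O[C@H](CO[Si](C)(C)C(C)(C)C)C(=O)c2cc(OC)c(OC)c(OC)c2)c(OC)c1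
F3 | step 6 | (2R)-2-(4-allyl-2,6-dimethoxyphenoxy)-3-hydroxy-1-(3,4,5-trimethoxyphenyl)propan-1-one | C=CCc1cc(OC)c(O[C@H](CO)C(=O)c2cc(OC)c(OC)c(OC)c2)c(OC)c1
F4 | step 5 | trimethylsilyl (2R)-2-(4-allyl-2,6-dimethoxyphenoxy)-3-[(trimethylsilyl)oxy]propanoate | C=CCc1cc(OC)c(O[C@H](CO[Si](C)(C)C)C(=O)O[Si](C)(C)C)c(OC)c1
F5 | step 3 | methyl (2S)-3-[(tert-butyldimethylsilyl)oxy]-2-[(trifluoromethylsulfonyl)oxy]propanoate | COC(=O)[C@@H](OS(=O)(=O)C(F)(F)F)CO[Si](C)(C)C(C)(C)C
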